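You have 8.0 s in each set-up, and the question is how that time is spent.

common to all: base 0.0500 equiv

|  | substrate | reagent | time | remark |
|---|---|---|---|---|
| zeta | 5.0 mM | 1.00 equiv (fed, over 6.40 s) | 8.0 s | a stirred flask in which reagent is dosed at a steady rate over 6.40 s without added volume, worked up at 8.0 s |
| eta | 5.0 mM | 1.00 equiv |  | a single well-mixed tank run continuously and read at steady state, 8.0 s in it on average |
| beta | 5.0 mM (fed, over 6.40 s) | 1.00 equiv | 8.0 s | a stirred flask in which substrate is dosed at a steady rate over 6.40 s without added volume, worked up at 8.0 s |
| epsilon | 5.0 mM | 1.00 equiv | 8.0 s | a closed flask charged with all of it at once and left for 8.0 s |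

    substrate + reagent → target + by-product (k1 = 1.8 M⁻¹ s⁻¹)
    reagent + by-product ⇌ idle adduct, settled at all times (K2 = 390 M⁻¹)
    substrate + reagent + by-product → target + 2 by-product (k3 = 32000 M⁻² s⁻¹)
    base + by-product ⇌ salt, settled at all times (K4 = 2.2 × 10⁷ M⁻¹)

- the set-up with the highest amount of target at the outlet or at the end, in percent of the substrate put in ("none" if the first two lie within 2 percentage points) (zeta / eta / beta / epsilon / none)
- amount of target at the outlet or at the end, in percent of the substrate put in, zeta
- amount of target at the outlet or at the end, in percent of the substrate put in, eta
- amount of target at the outlet or at the end, in percent of the substrate put in, beta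
- amount of target at the outlet or at the end, in percent of the substrate put in, epsilon

- for by-product the idle adduct is counted in
- the stated concentrations are those of everything mixed, before any reaction; amounts are the same in each set-up
- the feed brings no volume worth counting
- run time (zeta): 8.0 s

Turn step 1 into a rate first: at the charged amounts it runs at 0.00900 s⁻¹, counted as a fraction of the charge. With base at its charged amount, step 4 holds 5500 parts of by-product as salt per part free, so step 3 sees little free by-product. You can therefore define the base-filling time, the induction period of this autocatalysis, as the time step 1 at that rate takes to make as much by-product as there is base: 5.56 s.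

Flask beta and flask epsilon look nearly the same, with equal amounts and equal time. In beta, however, substrate arrives steadily, so on average it enters at mid-dose and has 4.80 s to react. That is shorter than the base-filling time, so by this reckoning beta stays in its induction period, and I reckon 4.32 %. The rate of step 1 is the product of substrate and reagent, so flask zeta, dosing reagent over the same 6.40 s, gets the same reckoning. Flask epsilon has the full 8.0 s, longer than the base-filling time, and I reckon 7.20 % from step 1, leaving step 3 and the loss of reactants aside. For the tank, eta, one rough pass of its balance takes the by-product from step 1 over its average 8.0 s, subtracts the base, lets step 3 run on the excess at charged amounts, leaves the idle adduct and the loss of reactants aside, and gives 21.3 %. So I put eta ahead.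

The forecast also named eta, with 4.1 % for zeta, 4.1 % for beta, 7.5 % for epsilon and 33.9 % for the tank, which it said “sits permanently in by-product-rich conditions”. Its tank figure stands above my pass.

The simulation puts eta ahead, with the tank at 33.9 %, epsilon at 7.29 %, and zeta and beta at 4.13 % and 4.13 %. In flask beta step 1 ran while base was still taking up by-product: the target ended 0.870 % of the charge short of the base charged, its 4.80 s falling short of 5.56 s. Flask zeta dosed over 2.40 s instead has on the same reckoning 6.80 s, which is longer than 5.56 s, and it ends above its base fraction of 0.0500 equiv, at 5.89 %.

(The constants used here are those of an exercise, and the outcome is calculated.)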